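Cuts (retro): acyl groups and the C2/C3 acid level go on last. Then come C11–H (from an 11-ketone), C5–C10 (ring B), one C4–CH3, C6–C7, C7–C8, C8–O, C9–C10, the C14/C11 oxygens and C13–vinyl.
Forward: ring C is 3-methylcyclohexenone. A temporary oxane ring (O–C2–C1–C10–C9–C11) is closed as a mixed ketal on C11. Ring B (C5–C10) is closed last by a metal-hydride HAT radical 6-exo cyclisation, and acid then opens the oxane again.
Enabling feature: quaternary C10 carries a CH3 (H• plus an exocyclic CH2) and a C1–C2 arm lying in the bay beside the C11 oxygen (C2 and O11 are 1,5-related across C1–C10–C9–C11), so the arm can be tied back to C11. C5 carries CMe2CO2H, so C4 can be the sp2 α-carbon of an enoate with C5 as its β-carbon.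
Stereochemistry: C13 and C9 come from two catalyst-controlled conjugate additions (NHC–Cu, Rh/BINAP). C8 and C7 come from substrate control on the locked ring C (blocked β face, Cram chelate). C10 and C5 come from the chair transition state of the key step, and C11 from hydride delivery by the 8β-OH.

Key step: step 17

Assumption: locants follow isopimarane numbering. Ring B is C5–C6–C7–C8–C9–C10, ring C is C8–C9–C11–C12–C13–C14, and C2 and C3 are the carboxyl carbons. α is the face of H9 and β the face of C20.
Assumption: the sense of induction in steps 1 and 7 is assigned by analogy with the parent cyclohexenone cases. The other ligand enantiomer would be used if the sense turned out opposite.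

Step 1
Reactants: 1 3-methylcyclohex-2-en-1-one
Product: 2 (R)-3-methyl-3-[1-(trimethylsilyl)ethenyl]cyclohexanone
Conditions: HC≡CSiMe3, DIBAL-H, hexanes/THF, 55 °C; then 1, chiral sulfonate NHC–Ag complex (2.5 mol %), Cu(OTf)2 (5 mol %), THF, 22 °C
Reagents that add atoms: ethynyltrimethylsilane, C#C[Si](C)(C)C
Why: NHC–Cu-catalysed enantioselective conjugate addition of an α-silylvinylaluminium to a β-substituted cyclic enone, in which the chiral Cu complex selects the enone face and sets the all-carbon quaternary centre C13.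

Step 2
Reactants: 2 (R)-3-methyl-3-[1-(trimethylsilyl)ethenyl]cyclohexanone
Product: 3 (R)-3-ethenyl-3-methylcyclohexanone
Conditions: CF3CO2H, CH2Cl2, 22 °C
Reagents that add atoms: none
Why: Protodesilylation of the vinylsilane (ipso protonation, β-silyl cation, loss of silicon) unmasks the vinyl group without touching C13.

Step 3
Reactants: 3 (R)-3-ethenyl-3-methylcyclohexanone
Product: 4 (R)-5-ethenyl-5-methylcyclohex-2-enone
Conditions: IBX, DMSO, 70 °C
Reagents that add atoms: none
Why: IBX dehydrogenation of a ketone, where only C9–C8 can be desaturated because the other α-carbon (C12) is flanked by quaternary C13.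

Step 4
Reactants: 4 (R)-5-ethenyl-5-methylcyclohex-2-enone
Product: 5 (R)-2-ethenyl-2-methylcyclohex-5-ene-1,4-dione
Conditions: Rh2(cap)4 (1 mol %), t-BuOOH (70 % aq), ClCH2CH2Cl, 40 °C
Reagents that add atoms: tert-butyl hydroperoxide, CC(C)(C)OO
Why: Dirhodium caprolactamate/TBHP allylic oxidation of an enone to the ene-dione at the only allylic CH2 (C14), the same γ-oxidation next to a quaternary carbon as isophorone to ketoisophorone.

Step 5
Reactants: 5 (R)-2-ethenyl-2-methylcyclohex-5-ene-1,4-dione
Product: 6 (R)-6-ethenyl-4,4-dimethoxy-6-methylcyclohex-2-enone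
Conditions: HC(OMe)3, MeOH, p-TsOH (cat.), 0 °C to rt
Reagents that add atoms: trimethyl orthoformate, COC(OC)OC
Why: Acid-catalysed ketalisation goes to the C11 carbonyl because the C14 carbonyl is shielded by quaternary C13 (as in ketoisophorone), and the quaternary carbon rules out aromatisation.

Step 6
Reactants: 7 3-bromobut-3-en-1-ol
Product: 8 3-(4,4,5,5-tetramethyl-1,3,2-dioxaborolan-2-yl)but-3-en-1-ol
Conditions: B2pin2, PdCl2(dppf) (3 mol %), KOAc, dioxane, 80 °C
Reagents that add atoms: bis(pinacolato)diboron, CC1(C)OB(OC1(C)C)B1OC(C)(C)C(C)(C)O1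
Why: Miyaura borylation of an alkenyl bromide, which tolerates the free alcohol.

Step 7
Reactants: 6 (R)-6-ethenyl-4,4-dimethoxy-6-methylcyclohex-2-enone; 8 3-(4,4,5,5-tetramethyl-1,3,2-dioxaborolan-2-yl)but-3-en-1-ol
Product: 9 (2R,5S)-2-ethenyl-5-(4-hydroxybut-1-en-2-yl)-4,4-dimethoxy-2-methylcyclohexanone
Conditions: [Rh(OH)((S)-binap)]2 (3 mol % Rh), dioxane/H2O 10:1, 40 °C
Reagents that add atoms: none
Why: Hayashi–Miyaura Rh/BINAP-catalysed asymmetric 1,4-addition of an alkenylboron reagent to the only enone, where the catalyst delivers C10 to the β face of C9 (9α-H) and overrides the remote C13 centre.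

Step 8
Reactants: 9 (2R,5S)-2-ethenyl-5-(4-hydroxybut-1-en-2-yl)-4,4-dimethoxy-2-methylcyclohexanone
Product: 10 trans-fused oxane mixed ketal (ring O 11α equatorial; OMe 11β axial; 9α-H; exocyclic C10=C20H2; C14 ketone)
Conditions: PPTS (10 mol %), 4 Å MS, CH2Cl2, rt (equilibrating)
Reagents that add atoms: none
Why: Acid-catalysed transketalisation under equilibrium control, where both anomers place one oxygen syn-axial to C17 and keep an anomeric effect, so the trans-fused oxadecalin should prevail because it avoids the extra gauche contacts of the cis-fused form.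

Step 9
Reactants: 10 trans-fused oxane mixed ketal
Product: 12 8α-hydroxy ketone of the oxane ketal, via potassium enolate 11 (not isolated)
Conditions: KHMDS, THF, −78 °C; then 2-(phenylsulfonyl)-3-phenyloxaziridine, −78 °C
Reagents that add atoms: 2-(phenylsulfonyl)-3-phenyloxaziridine, O=S(=O)(N1OC1c1ccccc1)c1ccccc1
Why: Davis oxidation of the only possible enolate (toward C8, since C13 is quaternary), in which oxygen should enter from the open α face, a centre that is planarised again in step 11.

Step 10
Reactants: 12 8α-hydroxy ketone of the oxane ketal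
Product: 13 8α-(methoxymethoxy) ketone
Conditions: MOMCl, i-Pr2NEt, CH2Cl2, 0 °C to rt
Reagents that add atoms: chloromethyl methyl ether, COCCl
Why: Standard MOM ether formation puts a base-stable and chelating group on O8.

Step 11
Reactants: 13 8α-(methoxymethoxy) ketone
Product: 15 8β-(methoxymethoxy)-8α-(hydroxymethyl) ketone, via lithium enolate 14 (not isolated)
Conditions: LDA, THF, −78 °C; then CH2O (gas), −78 to −40 °C
Reagents that add atoms: formaldehyde, C=O
Why: Aldol addition of the tetrasubstituted α-alkoxy enolate to formaldehyde, where the axial 11β-OMe and the C17 methyl block the β face of locked ring C, so C7 enters from the α face and pushes O8 into the hindered axial 8β position.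

Step 12
Reactants: 15 8β-(methoxymethoxy)-8α-(hydroxymethyl) ketone
Product: 16 8β-(methoxymethoxy)-8α-carbaldehyde (C7 aldehyde)
Conditions: Dess–Martin periodinane, NaHCO3, CH2Cl2, 0 °C
Reagents that add atoms: none
Why: Buffered Dess–Martin oxidation of the neopentyl primary alcohol gives an aldehyde with no α-hydrogen to epimerise, and the ketal is spared.

Step 13
Reactants: 17 tiglic acid
Product: 18 tert-butyl tiglate
Conditions: Cl3CC(=NH)Ot-Bu, BF3·OEt2 (cat.), cyclohexane/CH2Cl2, rt
Reagents that add atoms: tert-butyl 2,2,2-trichloroacetimidate, CC(C)(C)OC(=N)C(Cl)(Cl)Cl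
Why: Acid-catalysed tert-butylation of a carboxylic acid by the trichloroacetimidate.

Step 14
Reactants: 18 tert-butyl tiglate
Product: 20 1-tert-butoxy-1-(tert-butyldimethylsilyloxy)-2-methylbuta-1,3-diene, via lithium dienolate 19 (not isolated)
Conditions: LDA, DMPU, THF, −78 °C; then TBSCl
Reagents that add atoms: tert-butyldimethylsilyl chloride, C[Si](C)(Cl)C(C)(C)C
Why: γ-Deprotonation of the tiglate and O-silylation give the vinylketene silyl acetal used in vinylogous Mukaiyama aldol reactions.

Step 15
Reactants: 16 8β-(methoxymethoxy)-8α-carbaldehyde; 20 1-tert-butoxy-1-(tert-butyldimethylsilyloxy)-2-methylbuta-1,3-diene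
Product: 21 7-hydroxy (E)-enoate (C7–OH anti to O8; chain C6H2–C5H=C4(CH3)–CO2t-Bu)
Conditions: MgBr2·OEt2 (3 equiv), CH2Cl2, −78 to −40 °C; aq NH4Cl
Reagents that add atoms: none
Why: Chelation-controlled vinylogous Mukaiyama aldol reaction, in which Mg2+ ties O7 to the MOM-bearing O8 (Cram chelate) and the γ-carbon of 20 attacks C7 from the side of the flat C14 carbonyl, away from the C10 arm on C9, giving the 7-OH anti to O8 (7α after ring closure) and the (E)-enoate.

Step 16
Reactants: 21 7-hydroxy (E)-enoate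
Product: 22 7-O-triethylsilyl ether (cyclisation precursor)
Conditions: TESCl, imidazole, DMAP (cat.), DMF, rt
Reagents that add atoms: chlorotriethylsilane, CC[Si](Cl)(CC)CC
Why: Silylation of the secondary alcohol blocks retro-aldol cleavage of C7–C8 in the later base step.

Step 17
Reactants: 22 7-O-triethylsilyl ether (cyclisation precursor)
Product: 24 ring-B-closed tricyclic ester (C20 methyl β axial; C1 equatorial in the oxane; H5 α; C4 epimers), via tertiary C10 radical 23 (not isolated)
Conditions: Fe(dibm)3 (20 mol %), PhSiH3, Na2HPO4, EtOH (0.01 M), 60 °C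
Reagents that add atoms: none
Why: An iron hydride transfers H• to the terminal CH2 (C20) of the 1,1-disubstituted alkene, the nucleophilic tertiary C10 radical 23 adds 6-exo-trig to C5 (the β-carbon of the tethered tiglate), and the α-ester radical is reduced by Fe(II) and protonated by EtOH; this is the intramolecular form of the iron-mediated reductive olefin coupling (Giese-type addition), an established way to make quaternary carbons. Ring B closes through a chair-like 6-exo transition state trans-fused to ring C, because C7 on C8 and C10 on C9 are both equatorial. At C10 the oxane ring holds C1 anti to C8, so only the radical lobe anti to C11 can reach C5 through a chair, which makes the new CH3 (C20) axial β and leaves C1 equatorial. At C5 the enoate arm sits pseudo-equatorial in that chair (Beckwith–Houk model), giving H5 α trans to C20, while C4 forms as an epimer mixture that step 18 erases. The step needs HAT to the 1,1-disubstituted alkene rather than to the neopentyl monosubstituted C13 vinyl or the electron-poor enoate, which the faster formation of a tertiary radical and a limited charge of silane should secure, and high dilution should let ring closure outrun reduction of 23.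

Step 18
Reactants: 24 ring-B-closed tricyclic ester
Product: 26 gem-dimethyl tert-butyl ester, via lithium ester enolate 25 (not isolated)
Conditions: LDA, DMPU, THF, −78 to −40 °C; then MeI
Reagents that add atoms: iodomethane, CI
Why: Enolate alkylation at the only enolisable position (the C14 ketone has no α-hydrogen) erases the C4 stereocentre and completes the CMe2 group.

Step 19
Reactants: 26 gem-dimethyl tert-butyl ester
Product: 27 11-keto 2,7α,8β-triol 3-carboxylic acid (oxane opened)
Conditions: TFA/H2O/CH2Cl2, 0 °C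
Reagents that add atoms: water, O
Why: Aqueous acid removes all acid-labile helpers at once (TES, MOM, tert-butyl ester) and hydrolyses the mixed ketal, which opens the temporary oxane to the C11 ketone and the C2 alcohol.

Step 20
Reactants: 27 11-keto 2,7α,8β-triol 3-carboxylic acid
Product: 29 7α-acetate 2-O-TBS ether 11-ketone, via C2 silyl ether 28 (not isolated)
Conditions: TBSCl, imidazole, CH2Cl2, 0 °C; then Ac2O, DMAP, pyridine, rt; aq work-up
Reagents that add atoms: tert-butyldimethylsilyl chloride, C[Si](C)(Cl)C(C)(C)C; acetic anhydride, CC(=O)OC(C)=O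
Why: Rate-selective silylation of the only primary alcohol is followed by DMAP-catalysed acetylation of the only secondary alcohol, while the tertiary 8β-OH stays free and any silyl ester or mixed anhydride of the hindered acid is hydrolysed on work-up.

Step 21
Reactants: 29 7α-acetate 2-O-TBS ether 11-ketone
Product: 30 11α-alcohol
Conditions: Me4NBH(OAc)3, MeCN/AcOH 1:1, −20 °C
Reagents that add atoms: none
Why: Saksena–Evans hydroxyl-directed reduction, in which the axial 8β-OH binds boron and delivers hydride to the β face of the β-hydroxy ketone to give the 1,3-anti diol (equatorial 11α-OH) that external hydride would not give, while the C14 ketone between two quaternary carbons stays inert.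

Step 22
Reactants: 30 11α-alcohol
Product: 31 11α-benzoate
Conditions: BzCl, DMAP, pyridine, CH2Cl2, rt to 40 °C; aq NaHCO3 work-up
Reagents that add atoms: benzoyl chloride, O=C(Cl)c1ccccc1
Why: DMAP-catalysed benzoylation of the only secondary alcohol, and with C2 still a silyl ether no δ-lactone can form.

Step 23
Reactants: 31 11α-benzoate
Product: 33 CNP0315860.1, via C2 primary alcohol 32 (not isolated)
Conditions: CrO3, H2SO4, H2O/acetone (Jones), 0 °C
Reagents that add atoms: water, O
Why: Jones oxidation cleaves the primary TBS ether in the acidic medium and oxidises C2 through the aldehyde hydrate to the acid, and should leave the esters, the tertiary α-ketol and the vinyl group untouched.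

Compound list
1 | 3-methylcyclohex-2-en-1-one | CC1=CC(=O)CCC1 | starting material
2 | (R)-3-methyl-3-[1-(trimethylsilyl)ethenyl]cyclohexanone | C=C([Si](C)(C)C)[C@@]1(C)CC(=O)CCC1 | intermediate
3 | (R)-3-ethenyl-3-methylcyclohexanone | C=C[C@@]1(C)CC(=O)CCC1 | intermediate
4 | (R)-5-ethenyl-5-methylcyclohex-2-enone | C=C[C@@]1(C)CC(=O)C=CC1 | intermediate
5 | (R)-2-ethenyl-2-methylcyclohex-5-ene-1,4-dione | C=C[C@@]1(C)CC(=O)C=CC1=O | intermediate
6 | (R)-6-ethenyl-4,4-dimethoxy-6-methylcyclohex-2-enone | C=C[C@@]1(C)CC(OC)(OC)C=CC1=O | intermediate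
7 | 3-bromobut-3-en-1-ol | C=C(Br)CCO | starting material
8 | 3-(4,4,5,5-tetramethyl-1,3,2-dioxaborolan-2-yl)but-3-en-1-ol | C=C(CCO)B1OC(C)(C)C(C)(C)O1 | intermediate
9 | (2R,5S)-2-ethenyl-5-(4-hydroxybut-1-en-2-yl)-4,4-dimethoxy-2-methylcyclohexanone | C=C[C@@]1(C)CC(OC)(OC)[C@H](C(=C)CCO)CC1=O | intermediate
10 | trans-fused oxane mixed ketal (ring O 11α; OMe 11β; 9α-H; C10=C20H2; C14 ketone) | C=C[C@@]1(C)C[C@@]2(OC)OCCC(=C)[C@@H]2CC1=O | intermediate
11 | potassium C8=C14 enolate of 10 | C=C[C@@]1(C)C[C@@]2(OC)OCCC(=C)[C@@H]2C=C1O[K] | intermediate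
12 | 8α-hydroxy ketone of the oxane ketal | C=C[C@@]1(C)C[C@@]2(OC)OCCC(=C)[C@@H]2[C@@H](O)C1=O | intermediate
13 | 8α-(methoxymethoxy) ketone | C=C[C@@]1(C)C[C@@]2(OC)OCCC(=C)[C@@H]2[C@@H](OCOC)C1=O | intermediate
14 | lithium C8=C14 enolate of 13 | C=C[C@@]1(C)C[C@@]2(OC)OCCC(=C)[C@@H]2C(OCOC)=C1O[Li] | intermediate
15 | 8β-(methoxymethoxy)-8α-(hydroxymethyl) ketone | C=C[C@@]1(C)C[C@@]2(OC)OCCC(=C)[C@@H]2[C@@](OCOC)(CO)C1=O | intermediate
16 | 8β-(methoxymethoxy)-8α-carbaldehyde (C7 aldehyde) | C=C[C@@]1(C)C[C@@]2(OC)OCCC(=C)[C@@H]2[C@@](OCOC)(C=O)C1=O | intermediate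
17 | tiglic acid | C/C=C(\C)C(=O)O | starting material
18 | tert-butyl tiglate | C/C=C(\C)C(=O)OC(C)(C)C | intermediate
19 | lithium dienolate of 18 | C=CC(C)=C(O[Li])OC(C)(C)C | intermediate
20 | 1-tert-butoxy-1-(tert-butyldimethylsilyloxy)-2-methylbuta-1,3-diene | C=CC(C)=C(OC(C)(C)C)O[Si](C)(C)C(C)(C)C | intermediate
21 | 7-hydroxy (E)-enoate | C=C[C@@]1(C)C[C@@]2(OC)OCCC(=C)[C@@H]2[C@@](OCOC)([C@H](O)C/C=C(\C)C(=O)OC(C)(C)C)C1=O | intermediate
22 | 7-O-triethylsilyl ether (cyclisation precursor) | C=C[C@@]1(C)C[C@@]2(OC)OCCC(=C)[C@@H]2[C@@](OCOC)([C@H](O[Si](CC)(CC)CC)C/C=C(\C)C(=O)OC(C)(C)C)C1=O | intermediate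
23 | tertiary C10 radical | C=C[C@@]1(C)C[C@@]2(OC)OCC[C](C)[C@@H]2[C@@](OCOC)([C@H](O[Si](CC)(CC)CC)C/C=C(\C)C(=O)OC(C)(C)C)C1=O | intermediate
24 | ring-B-closed tricyclic ester (C4 epimers) | C=C[C@@]1(C)C[C@@]2(OC)OCC[C@]3(C)[C@@H]2[C@](OCOC)(C1=O)[C@H](O[Si](CC)(CC)CC)C[C@H]3C(C)C(=O)OC(C)(C)C | intermediate
25 | lithium ester enolate of 24 | C=C[C@@]1(C)C[C@@]2(OC)OCC[C@]3(C)[C@@H]2[C@](OCOC)(C1=O)[C@H](O[Si](CC)(CC)CC)C[C@H]3C(C)=C(O[Li])OC(C)(C)C | intermediate
26 | gem-dimethyl tert-butyl ester | C=C[C@@]1(C)C[C@@]2(OC)OCC[C@]3(C)[C@@H]2[C@](OCOC)(C1=O)[C@H](O[Si](CC)(CC)CC)C[C@H]3C(C)(C)C(=O)OC(C)(C)C | intermediate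
27 | 11-keto 2,7α,8β-triol 3-carboxylic acid | C=C[C@@]1(C)CC(=O)[C@@H]2[C@@](C)(CCO)[C@H](C(C)(C)C(=O)O)C[C@@H](O)[C@@]2(O)C1=O | intermediate
28 | C2 silyl ether of 27 | C=C[C@@]1(C)CC(=O)[C@@H]2[C@@](C)(CCO[Si](C)(C)C(C)(C)C)[C@H](C(C)(C)C(=O)O)C[C@@H](O)[C@@]2(O)C1=O | intermediate
29 | 7α-acetate 2-O-TBS ether 11-ketone | C=C[C@@]1(C)CC(=O)[C@@H]2[C@@](C)(CCO[Si](C)(C)C(C)(C)C)[C@H](C(C)(C)C(=O)O)C[C@@H](OC(C)=O)[C@@]2(O)C1=O | intermediate
30 | 11α-alcohol | C=C[C@@]1(C)C[C@@H](O)[C@@H]2[C@@](C)(CCO[Si](C)(C)C(C)(C)C)[C@H](C(C)(C)C(=O)O)C[C@@H](OC(C)=O)[C@@]2(O)C1=O | intermediate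
31 | 11α-benzoate | C=C[C@@]1(C)C[C@@H](OC(=O)c2ccccc2)[C@@H]2[C@@](C)(CCO[Si](C)(C)C(C)(C)C)[C@H](C(C)(C)C(=O)O)C[C@@H](OC(C)=O)[C@@]2(O)C1=O | intermediate
32 | C2 primary alcohol | C=C[C@@]1(C)C[C@@H](OC(=O)c2ccccc2)[C@@H]2[C@@](C)(CCO)[C@H](C(C)(C)C(=O)O)C[C@@H](OC(C)=O)[C@@]2(O)C1=O | intermediate
33 | CNP0315860.1 | C=C[C@@]1(C)C[C@@H](OC(=O)c2ccccc2)[C@@H]2[C@@](C)(CC(=O)O)[C@H](C(C)(C)C(=O)O)C[C@@H](OC(C)=O)[C@@]2(O)C1=O | target

Total step count: 23. Longest linear sequence: 20 (steps 1–5, 7–12, 15–23).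

Steps most likely to fail

Step 17. The C10 radical may be reduced before it closes the ring, because the incoming C20 methyl is crowded by the 11β-OMe and the 8β-OMOM. Hydrogen-atom transfer may also reach the C13 vinyl group, and the ketal methoxy may exchange with ethanol. The fallback sets out from 22 and uses no metal hydride.
- Buffered mCPBA should epoxidise the electron-rich 1,1-disubstituted alkene to the C10–C20 spiro-epoxide F1.
- Cp2TiCl (Nugent–RajanBabu reductive epoxide opening) generates the same tertiary C10 radical, and 6-exo addition to the enoate should give the ring-closed C20 primary alcohol F2.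
- Thiocarbonyldiimidazole converts it into the imidazole-1-carbothioate F3.
- Barton–McCombie deoxygenation (Bu3SnH, AIBN, toluene, reflux) comes back to the route at 24.

Step 15. The Lewis acid may ionise the strained mixed ketal. The activated C7 aldehyde may undergo an intramolecular carbonyl-ene reaction with the C10 methylene, and chelation control may erode. The fallback sets out from 16 and builds the chain without a Lewis acid.
- The lithium enolate of ethyl acetate (THF, −78 °C, lithium chelate to the MOM ether) should give the β-hydroxy ethyl ester F4.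
- TESCl gives the 7-O-triethylsilyl ester F5.
- DIBAL-H at −78 °C gives the C5 aldehyde F6.
- Wittig olefination with tert-butyl 2-(triphenylphosphoranylidene)propanoate comes back to the route at 22.

Step 19. Strong acid may promote loss of the 8β-OH from the newly freed β-hydroxy ketone, or cleavage of C7–C8. The fallback sets out from 26 and unmasks in stages, so that O8 stays blocked while protic acid is present.
- AcOH/THF/H2O removes only the TES group and the ketal, to give the 11-keto 2,7-diol F7 with the MOM ether and tert-butyl ester intact.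
- TBSCl then Ac2O, as in step 20, give the 7-acetate 2-O-TBS ether F8.
- TMSOTf/2,2'-bipyridyl followed by water removes the MOM group and the tert-butyl ester under non-protic conditions and comes back to the route at 29.

Further compounds
F1 | step 17 | C10–C20 spiro-epoxide of 22 | C=C[C@@]1(C)C[C@@]2(OC)OCCC3(CO3)[C@@H]2[C@@](OCOC)([C@H](O[Si](CC)(CC)CC)C/C=C(\C)C(=O)OC(C)(C)C)C1=O
F2 | step 17 | ring-closed C20 primary alcohol | C=C[C@@]1(C)C[C@@]2(OC)OCC[C@]3(CO)[C@@H]2[C@](OCOC)(C1=O)[C@H](O[Si](CC)(CC)CC)C[C@H]3C(C)C(=O)OC(C)(C)C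
F3 | step 17 | imidazole-1-carbothioate of F2 | C=C[C@@]1(C)C[C@@]2(OC)OCC[C@]3(COC(=S)n4ccnc4)[C@@H]2[C@](OCOC)(C1=O)[C@H](O[Si](CC)(CC)CC)C[C@H]3C(C)C(=O)OC(C)(C)C
F4 | step 15 | β-hydroxy ethyl ester | C=C[C@@]1(C)C[C@@]2(OC)OCCC(=C)[C@@H]2[C@@](OCOC)([C@H](O)CC(=O)OCC)C1=O
F5 | step 15 | 7-O-triethylsilyl ester | C=C[C@@]1(C)C[C@@]2(OC)OCCC(=C)[C@@H]2[C@@](OCOC)([C@H](O[Si](CC)(CC)CC)CC(=O)OCC)C1=O
F6 | step 15 | C5 aldehyde | C=C[C@@]1(C)C[C@@]2(OC)OCCC(=C)[C@@H]2[C@@](OCOC)([C@H](O[Si](CC)(CC)CC)CC=O)C1=O
F7 | step 19 | 11-keto 2,7-diol with MOM ether and tert-butyl ester intact | C=C[C@@]1(C)CC(=O)[C@@H]2[C@@](C)(CCO)[C@H](C(C)(C)C(=O)OC(C)(C)C)C[C@@H](O)[C@@]2(OCOC)C1=O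
F8 | step 19 | 7-acetate 2-O-TBS ether of F7 | C=C[C@@]1(C)CC(=O)[C@@H]2[C@@](C)(CCO[Si](C)(C)C(C)(C)C)[C@H](C(C)(C)C(=O)OC(C)(C)C)C[C@@H](OC(C)=O)[C@@]2(OCOC)C1=O
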